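| flask | E | Z | remark | time |
|---|---|---|---|---|
| dawn | 0.013 M | 0.60 equiv | run made earlier |  |
| noon | 0.013 M | 0.30 equiv | run made earlier |  |
| dusk | 0.013 M | 0.45 equiv | run made earlier |  |
| spring | 0.026 M | 0.60 equiv | run made earlier |  |
| north-west | 0.013 M (fed, over 20 min) | 0.600 equiv | all else is in the flask from the start; the feed brings no volume worth counting | 1.5 h |
| south-east | 0.013 M | 0.600 equiv (fed, over 20 min) | all else is in the flask from the start; the feed brings no volume worth counting | 1.5 h |
| south-west | 0.013 M | 0.600 equiv | everything together at the start | 1.5 h |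

| run | time / min | G / % | Q / % |
|---|---|---|---|
| dawn | 12.0 | 1.9 | 1.6 |
| dawn | 25.0 | 3.4 | 3.5 |
| dawn | 40.0 | 2.3 | 3.7 |
| dawn | 50.0 | 2.1 | 3.6 |
| dawn | 60.0 | 3.4 | 4.9 |
| dawn | 80.0 | 2.3 | 5.3 |
| dawn | 90.0 | 2.6 | 6.9 |
| noon | 8.00 | 0.4 | 0.5 |
| noon | 12.0 | 0.9 | 1.9 |
| noon | 15.0 | 0.2 | 2.2 |
| noon | 25.0 | 0.3 | 2.5 |
| noon | 40.0 | 0.5 | 3.7 |
| noon | 60.0 | 0.3 | 6.3 |
| noon | 90.0 | 0.3 | 8.8 |
| dusk | 8.00 | 0.5 | 1.0 |
| dusk | 12.0 | 1.1 | 1.9 |
| dusk | 15.0 | 2.6 | 2.6 |
| dusk | 25.0 | 1.2 | 2.6 |
| dusk | 40.0 | 1.1 | 2.9 |
| dusk | 60.0 | 1.0 | 5.6 |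
| dusk | 90.0 | 2.1 | 7.6 |
| spring | 20.0 | 2.7 | 2.5 |
| spring | 40.0 | 3.3 | 4.0 |
| spring | 50.0 | 3.1 | 5.0 |
| spring | 80.0 | 2.8 | 7.2 |
| spring | 90.0 | 2.5 | 8.4 |

(standard deviation of a reading: 0.5 percentage points)

- amounts and yields of L count D too
- given per volume of solution although it is solid: D
- the analysis behind the earlier runs scatters by 0.5 percentage points, standard deviation
- steps that have been proposed: L + E -> Q; X + Z -> L + G; J + Z -> L + X; E + Z -> L + J; D <-> L

- the flask with the highest share of G in G plus Q ("all alike" if they lie within 1.5 percentage points) (north-west / south-east / south-west / all alike)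
- share of G in G plus Q at the end, north-west
- share of G in G plus Q at the end, south-east
- share of G in G plus Q at the end, south-west

- Late in the dawn and spring runs G lies flat while Q climbs, so you need two numbers for the end share S = G/(G+Q), a selectivity. One is the plateau of G. The other is the Q clock s, the fraction of the charge turning to Q per minute after the rise of G, taken as the mean late slope of those runs 7.60 × 10⁻⁴ min⁻¹.
- My reckoning starts from the plateau, so take that first: dawn gives 2.68%, and the clock gives Q 6.84% at 1.5 h.
- G takes three exchanges, so I take it to follow the cube of the exposure of each E to Z. In north-west, the first E meets the full pool of Z and later E a pool already drawn down. I take the exposure to fall in a straight line to nothing, and then the mean cube exceeds the cube of the mean by F = 2.00.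
- The scatter of one reading spread over the dawn span puts 1.00 × 10⁻⁴ min⁻¹ on s, and that moves the reckoned S in north-west by 3.5 percentage points.
- Between F of one and the full F, S moves by 16 points, so F must be known better than s.
- I therefore expect 43.9% in north-west, and 28.2% in south-east and south-west, taking F as one there.
- The forecast says north-west: 41% (33% to 55%), 30% and 28%, reasoning that “Feeding E into excess Z over-exchanges the early E”. Its north-west figure lies 3 points below mine.

    L + E → Q (k = 2.80 L mol⁻¹ min⁻¹)
    X + Z → L + G (k = 55.0 L mol⁻¹ min⁻¹)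
    J + Z → L + X (k = 50.0 L mol⁻¹ min⁻¹)
    E + Z → L + J (k = 48.0 L mol⁻¹ min⁻¹)
    D ⇌ L, rate k5*(cs5 - [L]) while solid is left; crystals form when [L] > cs5 (solubility = 0.480 mM, k = 1.90 min⁻¹)

- North-west, south-east and south-west give 56.5%, 27.1% and 27.7%. G in north-west is 3.27 times that in south-west, against my F of 2.00, and Q in north-west is 6.72%, against the clock's 6.84%. Read north-west at 6.0 h: G stays 8.71%, the clock gives Q 27.4%, and the flask holds 24.6%. The reckoned S is 24.1%, and the flask gives 26.2%.

The readings were generated by integration from invented constants; the scatter is artificial.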